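**Analysis of the target**

Target 19 is a 3-O-methyl dihydroflavonol: a chroman-4-one (rings A and C) with a 2,5-dihydroxy-4-methoxyphenyl group (ring B) on C2, a methoxy group on C3, a hydroxyl on C5 and methoxy groups on C6 and C7. C2 and C3 are adjacent stereocentres, both R and trans, so the aryl and methoxy groups are both equatorial on ring C. C3 is alpha to the C4 ketone and beta to the ring oxygen O1, so base can epimerise it or open ring C by expelling the O1 phenoxide. C2 is a benzylic ether carbon on a very electron-rich ring and can ionise under acid; reclosure favours the trans isomer as long as C3 holds. Ring B is a hydroquinone and oxidises readily in base and air, and the seven oxygen substituents must end as three phenols and four methyl ethers. The difficulty is that the C2–C3–C4 unit is a beta-aryloxy alpha-methoxy ketone that tolerates neither base nor strong acid, so both stereocentres and ring C should be in place before the ketone exists. The strategy rests on O1 being an aryl ether oxygen on C8a, which is ortho to C4a, the carbon carrying C4. A bromine on C8a of an acyclic C4 carbinol can therefore be replaced by the C2 hydroxyl without breaking any bond to C2 or C3. The 5-methoxy group lies peri to the C4 carbonyl and can be cleaved by chelation, so ring A can be carried as a plain trimethoxyarene.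

**Retrosynthetic reasoning**

19 from 18. The last cut removes the two benzyl groups from the ring B oxygens and the methyl group from O5, leading back to chromanone 18. It is placed last because the free hydroquinone is the most fragile part of 19. The O5 methyl ether can only be distinguished from the other four once the C4 carbonyl is there to chelate a Lewis acid. The forward step must cleave three ethers under non-basic, non-oxidising conditions and spare the methyl ethers on O3, O6, O7 and O4'.

18 from 17. The C4 carbonyl is traced back to the carbinol of chroman-4-ol 17. This postpones the beta-aryloxy ketone to the penultimate step, so nothing basic ever meets it. The forward step is a buffered oxidation of a benzylic alcohol; the C4 configuration is irrelevant because the centre is destroyed.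

17 from 16. The O1–C8a bond is cut, giving the acyclic bromo diol 16. This is the only ring C bond whose formation touches neither stereocentre, and the C2 oxygen is already in place as an aldol hydroxyl. The forward reaction must join a secondary alkoxide to a hindered, electron-rich aryl bromide and must choose the C2 hydroxyl over the C4 hydroxyl; ring size decides that.

16 from 15, and 15 from 11 and 14. The C4–C4a bond is cut between aldehyde 11 and the ortho-bromoaryl Grignard reagent 14. This puts the bromine where the etherification needs it and creates C4 directly as a carbinol. The C2 oxygen is masked as a silyl ether in 11 and 15, so that only one alkoxide is present during the addition and the aldehyde cannot undergo retro-aldol cleavage. The forward addition needs no particular selectivity at C4.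

11 from 10, 10 from 9, and 9 from 7 and 4. The C2–C3 bond is cut as an anti-glycolate aldol between the N-methoxyacetyl oxazolidinethione 7, through its titanium enolate 8, and the ring B aldehyde 4. This one step sets both stereocentres of 19 and brings in the O3 methyl group, so no late methylation of a sensitive ketol is needed. The forward sequence is aldol, silylation to 10 and reductive release of the auxiliary to give 11.

Building blocks. Aldehyde 4 comes from 2-methoxyhydroquinone 1 by benzylation to 2 and formylation para to the methoxy group. Imide 7 comes from auxiliary 5 and methoxyacetyl chloride 6. Grignard reagent 14 comes from 5-bromo-1,2,3-trimethoxybenzene 12 by iodination to 13 and selective iodine–magnesium exchange.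

**Alternatives that were turned down**

Alternative 1: The C4–C4a bond is cut, with C4 stored as the carbonyl of a lactone on the 2'-oxygen of ring B. This is (3R,4R)-6-(benzyloxy)-4-(2-bromo-3,4,5-trimethoxyphenoxy)-3,7-dimethoxy-3,4-dihydro-2H-chromen-2-one A1. In the forward step an alkyllithium exchanges the bromine at the future C4a at very low temperature. The aryllithium attacks the lactone carbonyl and collapse of the adduct releases the 2'-phenoxide, giving (2R,3R)-2-[5-(benzyloxy)-2-hydroxy-4-methoxyphenyl]-3,5,6,7-tetramethoxychroman-4-one A2.
- For: the ketone is reached directly, with no redox adjustment. The 2'-oxygen is unmasked in the same step, and no metal-catalysed C–O coupling is needed. On redox economy it is stronger than the chosen route.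
- Against: in A1 the C3 hydrogen is alpha to the lactone carbonyl and the ring A aryloxy group is beta to it, so any organolithium can cause elimination or epimerisation. The newly formed ketone is more electrophilic than the lactone. Making A1 needs stereocontrolled formation of the benzylic O1–C2 ether from a hindered phenol at a centre that ionises readily, and the two ring B oxygens must be differentiated. A2 still needs the same final ether cleavages.
- Comparison: the chosen strategy spends one oxidation step but keeps strong base away from every intermediate that has an acidic C3 hydrogen, and its precursor comes from a simple aldol.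

Alternative 2: Both O1–C8a and C4–C4a are cut. Fluoride converts 3,4,5-trimethoxy-2-(trimethylsilyl)phenyl trifluoromethanesulfonate A3 into 3,4,5-trimethoxybenzyne A4. The alkoxide of methyl (2R,3R)-3-[2,5-bis(benzyloxy)-4-methoxyphenyl]-3-hydroxy-2-methoxypropanoate A5 adds to the aryne carbon remote from the neighbouring methoxy group. The resulting aryl anion acylates itself on the ester to give (2R,3R)-2-[2,5-bis(benzyloxy)-4-methoxyphenyl]-3,5,6,7-tetramethoxychroman-4-one A6, which is the same compound as 18.
- For: it is the most convergent plan. Two bonds and ring C form in one step at the ketone oxidation level, and A5 comes from the same aldol chemistry. It would save about three steps (silylation, desilylation, oxidation), and the methoxy group helps the regiochemistry of the addition. On step count it is clearly stronger.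
- Against: a hindered secondary alkoxide must capture an aryne intermolecularly. That alkoxide is the aldolate of a beta-hydroxy ester, so retro-aldol cleavage competes under the basic fluoride conditions. The aryl anion may be protonated before it reaches the ester. The product, a beta-aryloxy alpha-methoxy ketone, is exposed to the same base and can epimerise at C3 or open. A3 itself takes several steps.
- Comparison: the chosen strategy gives up step economy so that each bond is made by an intramolecular or chelation-controlled reaction and no aldolate or beta-oxy ketone meets base.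

Alternative 3: The C3–C4 bond is cut. A chiral N-heterocyclic carbene, made from a triazolium precatalyst and an amine base, turns the ring A aldehyde of rac-2-[2,5-bis(benzyloxy)-4-methoxyphenyl]-2-(2-formyl-3,4,5-trimethoxyphenoxy)acetaldehyde A7 into an acyl anion equivalent. This adds to the aliphatic aldehyde while the C2 epimers interconvert by enolisation, giving (2R,3R)-2-[2,5-bis(benzyloxy)-4-methoxyphenyl]-3-hydroxy-5,6,7-trimethoxychroman-4-one A8.
- For: enantiocontrol is catalytic, no auxiliary is used, both stereocentres arise from a racemate in one step, and A7 is easy to assemble. It is stronger on atom economy and on chiral material.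
- Against: the carbene must choose the ring A aldehyde, which has two ortho substituents, over the unhindered aliphatic aldehyde; otherwise the regioisomeric ketol forms. The enol needed for the dynamic resolution can also expel the aryloxide. The product is a secondary alpha-ketol prone to epimerisation. A8 has a free 3-hydroxyl, so a late O-methylation of a base-sensitive dihydroflavonol is still required.
- Comparison: the chosen route brings the 3-methoxy group in with building block 6 and fixes C2 and C3 by a well-understood auxiliary aldol, at the price of stoichiometric chirality.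

Key step: step 10

Assumption: in the open-transition-state aldol of step 4 the aldehyde is taken to attack the face of the sulfur-chelated titanium enolate 8 that is remote from the benzyl group, so the (S)-auxiliary 5 leads to the (2R,3R) adduct 9; if the facial sense proves opposite, the (R)-enantiomer of 5 is used and nothing else changes.

**Steps**

Step 1
Reactants: 1 2-methoxyhydroquinone
Product: 2 1,4-bis(benzyloxy)-2-methoxybenzene
Conditions: BnBr, K2CO3, DMF, 60 °C, under N2
Reagents that add atoms: benzyl bromide, BrCc1ccccc1
Why: Williamson etherification of both phenols; nitrogen is used because the hydroquinone anion oxidises in air.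

Step 2
Reactants: 2 1,4-bis(benzyloxy)-2-methoxybenzene
Product: 4 2,5-bis(benzyloxy)-4-methoxybenzaldehyde, via aryl iminium chloride 3 (not isolated)
Conditions: POCl3, DMF, 0 → 70 °C; then H2O
Reagents that add atoms: N,N-dimethylformamide, CN(C)C=O; water, O
Why: Vilsmeier–Haack formylation; the chloroiminium ion attacks the position para to the methoxy group and ortho to a benzyloxy group, the only unhindered site activated by two donors, and iminium salt 3 is hydrolysed on aqueous work-up.

Step 3
Reactants: 5 (S)-4-benzyl-1,3-oxazolidine-2-thione; 6 methoxyacetyl chloride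
Product: 7 (S)-4-benzyl-3-(methoxyacetyl)-1,3-oxazolidine-2-thione
Conditions: Et3N, CH2Cl2, 0 °C → rt
Reagents that add atoms: none
Why: N-acylation of the oxazolidinethione by an acid chloride, the standard way to make N-glycolyl auxiliaries.

Step 4
Reactants: 7 (S)-4-benzyl-3-(methoxyacetyl)-1,3-oxazolidine-2-thione; 4 2,5-bis(benzyloxy)-4-methoxybenzaldehyde
Product: 9 (4S)-4-benzyl-3-[(2R,3R)-3-[2,5-bis(benzyloxy)-4-methoxyphenyl]-3-hydroxy-2-methoxypropanoyl]-1,3-oxazolidine-2-thione, via chlorotitanium enolate 8 (not isolated)
Conditions: TiCl4, i-Pr2NEt, CH2Cl2, −78 °C; then 4 premixed with TiCl4, −78 °C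
Reagents that add atoms: none
Why: Soft enolisation gives the Z titanium enolate 8, held by the methoxy oxygen and the thione sulfur; the aldehyde, already bound to TiCl4, cannot coordinate the enolate metal, so the anti-selective glycolate aldol runs through an open transition state. Attack on the enolate face away from the benzyl group sets C3 as R, and the antiperiplanar approach sets C2 as R (2,3-anti).

Step 5
Reactants: 9 (4S)-4-benzyl-3-[(2R,3R)-3-[2,5-bis(benzyloxy)-4-methoxyphenyl]-3-hydroxy-2-methoxypropanoyl]-1,3-oxazolidine-2-thione
Product: 10 (4S)-4-benzyl-3-[(2R,3R)-3-[2,5-bis(benzyloxy)-4-methoxyphenyl]-3-[(tert-butyldimethylsilyl)oxy]-2-methoxypropanoyl]-1,3-oxazolidine-2-thione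
Conditions: TBSOTf, 2,6-lutidine, CH2Cl2, −78 → 0 °C
Reagents that add atoms: tert-butyldimethylsilyl trifluoromethanesulfonate, CC(C)(C)[Si](C)(C)OS(=O)(=O)C(F)(F)F
Why: Silylation of the secondary benzylic alcohol with a silyl triflate and a hindered base; it blocks retro-aldol cleavage and leaves only one alkoxide to be formed in step 8.

Step 6
Reactants: 10 (4S)-4-benzyl-3-[(2R,3R)-3-[2,5-bis(benzyloxy)-4-methoxyphenyl]-3-[(tert-butyldimethylsilyl)oxy]-2-methoxypropanoyl]-1,3-oxazolidine-2-thione
Product: 11 (2R,3R)-3-[2,5-bis(benzyloxy)-4-methoxyphenyl]-3-[(tert-butyldimethylsilyl)oxy]-2-methoxypropanal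
Conditions: i-Bu2AlH, CH2Cl2, −78 °C
Reagents that add atoms: none
Why: N-acyl oxazolidinethiones are reduced directly to aldehydes by i-Bu2AlH at low temperature with release of the auxiliary; the cold, non-basic conditions should leave the alpha-methoxy centre untouched, and 11 is used at once.

Step 7
Reactants: 12 5-bromo-1,2,3-trimethoxybenzene
Product: 13 1-bromo-2-iodo-3,4,5-trimethoxybenzene
Conditions: N-iodosuccinimide, CF3CO2H (cat.), MeCN, rt
Reagents that add atoms: N-iodosuccinimide, O=C1CCC(=O)N1I
Why: Electrophilic aromatic iodination; the two free positions are equivalent by symmetry and each is ortho and para to methoxy groups, so one equivalent of reagent gives a single mono-iodide.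

Step 8
Reactants: 13 1-bromo-2-iodo-3,4,5-trimethoxybenzene; 11 (2R,3R)-3-[2,5-bis(benzyloxy)-4-methoxyphenyl]-3-[(tert-butyldimethylsilyl)oxy]-2-methoxypropanal
Product: 15 (1R,2S,3R)-1-(2-bromo-4,5,6-trimethoxyphenyl)-3-[2,5-bis(benzyloxy)-4-methoxyphenyl]-3-[(tert-butyldimethylsilyl)oxy]-2-methoxypropan-1-ol, via arylmagnesium chloride 14 (not isolated)
Conditions: i-PrMgCl·LiCl, THF, −40 → −20 °C; then 11, −78 → −20 °C
Reagents that add atoms: none
Why: Iodine–magnesium exchange is much faster at C–I than at C–Br, and ortho-bromoaryl Grignard reagents are stable at these temperatures; addition to the aldehyde forms C4–C4a. Magnesium chelated between the aldehyde and alpha-methoxy oxygens (Cram chelate model) should favour the 1,2-syn carbinol shown, but this centre is removed in step 11 and any epimer converges there.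

Step 9
Reactants: 15 (1R,2S,3R)-1-(2-bromo-4,5,6-trimethoxyphenyl)-3-[2,5-bis(benzyloxy)-4-methoxyphenyl]-3-[(tert-butyldimethylsilyl)oxy]-2-methoxypropan-1-ol
Product: 16 (1R,2R,3R)-1-(2-bromo-4,5,6-trimethoxyphenyl)-3-[2,5-bis(benzyloxy)-4-methoxyphenyl]-2-methoxypropane-1,3-diol
Conditions: Bu4NF, THF, 0 °C → rt
Reagents that add atoms: none
Why: Fluoride cleavage of the silyl ether; the conditions are free of acid, which the two electron-rich benzylic carbinols would not tolerate.

Step 10
Reactants: 16 (1R,2R,3R)-1-(2-bromo-4,5,6-trimethoxyphenyl)-3-[2,5-bis(benzyloxy)-4-methoxyphenyl]-2-methoxypropane-1,3-diol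
Product: 17 (2R,3S,4R)-2-[2,5-bis(benzyloxy)-4-methoxyphenyl]-3,5,6,7-tetramethoxy-3,4-dihydro-2H-chromen-4-ol
Conditions: CuI (10 mol %), 3,4,7,8-tetramethyl-1,10-phenanthroline (20 mol %), Cs2CO3, toluene, 110 °C, under Ar
Reagents that add atoms: none
Why: This is an Ullmann-type intramolecular etherification of an aryl bromide by a secondary alcohol, a known way to close chromans. Cs2CO3 reversibly deprotonates the hydroxyl on the carbon bearing ring B (the future C2) and the alkoxide binds monovalent copper carrying the phenanthroline ligand; oxidative addition of the ortho C–Br bond gives a trivalent aryl copper alkoxide, and reductive elimination forms O1–C8a. Ring C closes as a six-membered ring with the oxygen attacking an arene carbon whose bromide leaves outside the ring (formally 6-exo). No stereocentre is created, and since no bond to C2 or C3 is broken the anti relation of 16 becomes the 2,3-trans relation of 17; the change of the C3 descriptor from R to S is only a change of substituent priorities. The one selectivity needed is between the two hydroxyls, and ring size secures it, because the other oxygen could only close a four-membered ring. With C4 held as a carbinol there is no carbonyl to permit retro-aldol cleavage, enolisation at C3 or expulsion of the aryloxide under carbonate at 110 °C. The electron-rich tetramethylphenanthroline ligand is chosen because it promotes C–O coupling of unactivated aryl bromides with aliphatic alcohols, and oxygen is excluded to prevent copper-mediated oxidation of the benzylic carbinols.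

Step 11
Reactants: 17 (2R,3S,4R)-2-[2,5-bis(benzyloxy)-4-methoxyphenyl]-3,5,6,7-tetramethoxy-3,4-dihydro-2H-chromen-4-ol
Product: 18 (2R,3R)-2-[2,5-bis(benzyloxy)-4-methoxyphenyl]-3,5,6,7-tetramethoxy-2,3-dihydro-4H-chromen-4-one
Conditions: Dess–Martin periodinane, pyridine, CH2Cl2, 0 °C → rt
Reagents that add atoms: none
Why: Dess–Martin oxidation of the benzylic secondary alcohol to the ketone; pyridine buffers the acetic acid so that the acid-labile C4 carbinol does not ionise, and nothing present is basic enough to enolise C3.

Step 12
Reactants: 18 (2R,3R)-2-[2,5-bis(benzyloxy)-4-methoxyphenyl]-3,5,6,7-tetramethoxy-2,3-dihydro-4H-chromen-4-one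
Product: 19 (2R,3R)-2-(2,5-dihydroxy-4-methoxyphenyl)-5-hydroxy-3,6,7-trimethoxy-2,3-dihydro-4H-chromen-4-one
Conditions: BCl3, pentamethylbenzene, CH2Cl2, −78 → 0 °C; then H2O
Reagents that add atoms: none
Why: BCl3 with pentamethylbenzene as a non-basic cation scavenger cleaves aryl benzyl ethers at −78 °C without benzylating the electron-rich rings. On warming, boron chelated between the C4 carbonyl and the peri 5-methoxy oxygen lets chloride remove only that methyl group, the known selective 5-O-demethylation of 5-methoxyflavanones. The medium is neither basic nor oxidising, so C3 and the hydroquinone are spared.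

**Compound list**

1 | 2-methoxyhydroquinone | COc1cc(O)ccc1O | starting material
2 | 1,4-bis(benzyloxy)-2-methoxybenzene | COc1cc(OCc2ccccc2)ccc1OCc1ccccc1 | intermediate
3 | N-{[2,5-bis(benzyloxy)-4-methoxyphenyl]methylidene}-N-methylmethanaminium chloride | COc1cc(OCc2ccccc2)c(C=[N+](C)C)cc1OCc1ccccc1.[Cl-] | intermediate (not isolated)
4 | 2,5-bis(benzyloxy)-4-methoxybenzaldehyde | COc1cc(OCc2ccccc2)c(C=O)cc1OCc1ccccc1 | intermediate
5 | (S)-4-benzyl-1,3-oxazolidine-2-thione | S=C1N[C@@H](Cc2ccccc2)CO1 | starting material
6 | methoxyacetyl chloride | COCC(Cl)=O | starting material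
7 | (S)-4-benzyl-3-(methoxyacetyl)-1,3-oxazolidine-2-thione | COCC(=O)N1C(=S)OC[C@@H]1Cc1ccccc1 | intermediate
8 | trichlorotitanium (Z)-1-[(4S)-4-benzyl-2-thioxo-1,3-oxazolidin-3-yl]-2-methoxyethen-1-olate | CO/C=C(\O[Ti](Cl)(Cl)Cl)N1C(=S)OC[C@@H]1Cc1ccccc1 | intermediate (not isolated)
9 | (4S)-4-benzyl-3-[(2R,3R)-3-[2,5-bis(benzyloxy)-4-methoxyphenyl]-3-hydroxy-2-methoxypropanoyl]-1,3-oxazolidine-2-thione | COc1cc(OCc2ccccc2)c([C@@H](O)[C@@H](OC)C(=O)N2C(=S)OC[C@@H]2Cc2ccccc2)cc1OCc1ccccc1 | intermediate
10 | (4S)-4-benzyl-3-[(2R,3R)-3-[2,5-bis(benzyloxy)-4-methoxyphenyl]-3-[(tert-butyldimethylsilyl)oxy]-2-methoxypropanoyl]-1,3-oxazolidine-2-thione | COc1cc(OCc2ccccc2)c([C@@H](O[Si](C)(C)C(C)(C)C)[C@@H](OC)C(=O)N2C(=S)OC[C@@H]2Cc2ccccc2)cc1OCc1ccccc1 | intermediate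
11 | (2R,3R)-3-[2,5-bis(benzyloxy)-4-methoxyphenyl]-3-[(tert-butyldimethylsilyl)oxy]-2-methoxypropanal | COc1cc(OCc2ccccc2)c([C@@H](O[Si](C)(C)C(C)(C)C)[C@@H](OC)C=O)cc1OCc1ccccc1 | intermediate
12 | 5-bromo-1,2,3-trimethoxybenzene | COc1cc(Br)cc(OC)c1OC | starting material
13 | 1-bromo-2-iodo-3,4,5-trimethoxybenzene | COc1cc(Br)c(I)c(OC)c1OC | intermediate
14 | (6-bromo-2,3,4-trimethoxyphenyl)magnesium chloride (LiCl complex) | COc1cc(Br)c([Mg]Cl)c(OC)c1OC | intermediate (not isolated)
15 | (1R,2S,3R)-1-(2-bromo-4,5,6-trimethoxyphenyl)-3-[2,5-bis(benzyloxy)-4-methoxyphenyl]-3-[(tert-butyldimethylsilyl)oxy]-2-methoxypropan-1-ol | COc1cc(OCc2ccccc2)c([C@@H](O[Si](C)(C)C(C)(C)C)[C@@H](OC)[C@H](O)c2c(Br)cc(OC)c(OC)c2OC)cc1OCc1ccccc1 | intermediate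
16 | (1R,2R,3R)-1-(2-bromo-4,5,6-trimethoxyphenyl)-3-[2,5-bis(benzyloxy)-4-methoxyphenyl]-2-methoxypropane-1,3-diol | COc1cc(OCc2ccccc2)c([C@@H](O)[C@@H](OC)[C@H](O)c2c(Br)cc(OC)c(OC)c2OC)cc1OCc1ccccc1 | intermediate
17 | (2R,3S,4R)-2-[2,5-bis(benzyloxy)-4-methoxyphenyl]-3,5,6,7-tetramethoxy-3,4-dihydro-2H-chromen-4-ol | COc1cc(OCc2ccccc2)c([C@H]2Oc3cc(OC)c(OC)c(OC)c3[C@@H](O)[C@@H]2OC)cc1OCc1ccccc1 | intermediate
18 | (2R,3R)-2-[2,5-bis(benzyloxy)-4-methoxyphenyl]-3,5,6,7-tetramethoxy-2,3-dihydro-4H-chromen-4-one | COc1cc(OCc2ccccc2)c([C@H]2Oc3cc(OC)c(OC)c(OC)c3C(=O)[C@@H]2OC)cc1OCc1ccccc1 | intermediate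
19 | (2R,3R)-2-(2,5-dihydroxy-4-methoxyphenyl)-5-hydroxy-3,6,7-trimethoxy-2,3-dihydro-4H-chromen-4-one | COc1cc(O)c([C@H]2Oc3cc(OC)c(OC)c(O)c3C(=O)[C@@H]2OC)cc1O | target

**Step count and risk**

Total step count: 12. Longest linear sequence: 10 steps (steps 1, 2, 4, 5, 6, 8, 9, 10, 11, 12, from 1 to 19).

Step 10 (key step). Most likely failure: slow oxidative addition at a bromide that is both electron-rich and ortho-substituted, so that hydrodebromination or catalyst deactivation by the chelating 1,3-diolate wins; traces of oxygen would cause oxidation of the benzylic carbinols. Fallback: the same O1–C8a bond is closed by an elimination–addition (aryne) path instead of a metal-catalysed coupling, setting out from 16 and coming back at 17. Excess lithium 2,2,6,6-tetramethylpiperidide in THF at −78 °C forms the dialkoxide and removes the only ring A hydrogen, which lies between the bromine and a methoxy group. On warming, bromide is lost and the tethered alkoxide adds to the nearer of the two strained carbons in a six-membered closure. The neighbouring methoxy group stabilises the aryl anion formed at the other carbon, which is protonated on work-up. No new compound is made (F0).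

Step 4. Most likely failure: erosion of anti selectivity or of facial control because the ortho-benzyloxy aldehyde binds TiCl4 as a bidentate ligand and changes the open transition state. Chelation-assisted loss of that benzyl ether and ionisation of the electron-rich benzylic titanium alkoxide are further risks. Fallback: a ligand-controlled Mukaiyama aldol in place of the auxiliary-controlled titanium aldol, setting out from 4 and 6 and coming back at 11. Acid chloride 6 and ethanethiol give S-ethyl 2-methoxyethanethioate F1, and enolisation with silylation gives (Z)-1-(ethylsulfanyl)-2-methoxy-1-[(trimethylsilyl)oxy]ethene F2. F2 adds to 4 with Sn(OTf)2, Bu2Sn(OAc)2 and a proline-derived chiral diamine, in the enantiomeric form that leads to the anti adduct S-ethyl (2R,3R)-3-[2,5-bis(benzyloxy)-4-methoxyphenyl]-3-hydroxy-2-methoxypropanethioate F3. Silylation as in step 5 gives S-ethyl (2R,3R)-3-[2,5-bis(benzyloxy)-4-methoxyphenyl]-3-[(tert-butyldimethylsilyl)oxy]-2-methoxypropanethioate F4, and i-Bu2AlH at −78 °C reduces the thioester to aldehyde 11.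

Step 8. Most likely failure: the hindered, basic Grignard reagent enolises the alpha-methoxy aldehyde (epimerisation, or loss of the beta-silyloxy group by elimination) instead of adding, or it loses magnesium halide on warming before it has reacted. Fallback: a Nozaki–Hiyama–Kishi coupling, setting out from 13 and 11 and coming back at 15. CrCl2 with catalytic NiCl2 in DMF inserts selectively into the C–I bond, and the aryl chromium species, which is not basic and does not eliminate the ortho bromide, adds to the aldehyde. Either carbinol epimer is acceptable because both converge at 18. No new compound is made (F0).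

Step 12. Most likely failure: over-demethylation (the O3 methyl ether next to the chelating carbonyl, or the O4' methyl ether beside a freed phenol) during the warming needed for the O5 methyl ether, or ionisation at C2 with epimerisation. Fallback: the two kinds of ether are removed by different mechanisms, setting out from 18 and coming back at 19. Hydrogenolysis (H2, Pd/C, EtOAc) removes both benzyl groups under neutral conditions to give (2R,3R)-2-(2,5-dihydroxy-4-methoxyphenyl)-3,5,6,7-tetramethoxy-2,3-dihydro-4H-chromen-4-one F5. AlCl3 in MeCN, a milder chelation-specific reagent, then cleaves only the peri O5 methyl ether to give 19.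

**Further compounds**

F1 | step 4 | S-ethyl 2-methoxyethanethioate | CCSC(=O)COC
F2 | step 4 | (Z)-1-(ethylsulfanyl)-2-methoxy-1-[(trimethylsilyl)oxy]ethene | CCS/C(O[Si](C)(C)C)=C\OC
F3 | step 4 | S-ethyl (2R,3R)-3-[2,5-bis(benzyloxy)-4-methoxyphenyl]-3-hydroxy-2-methoxypropanethioate | COc1cc(OCc2ccccc2)c([C@@H](O)[C@@H](OC)C(=O)SCC)cc1OCc1ccccc1
F4 | step 4 | S-ethyl (2R,3R)-3-[2,5-bis(benzyloxy)-4-methoxyphenyl]-3-[(tert-butyldimethylsilyl)oxy]-2-methoxypropanethioate | COc1cc(OCc2ccccc2)c([C@@H](O[Si](C)(C)C(C)(C)C)[C@@H](OC)C(=O)SCC)cc1OCc1ccccc1
F0 | step 8 | none | none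
F0 | step 10 | none | none
F5 | step 12 | (2R,3R)-2-(2,5-dihydroxy-4-methoxyphenyl)-3,5,6,7-tetramethoxy-2,3-dihydro-4H-chromen-4-one | COc1cc(O)c([C@H]2Oc3cc(OC)c(OC)c(OC)c3C(=O)[C@@H]2OC)cc1O
A1 | alternative 1 | (3R,4R)-6-(benzyloxy)-4-(2-bromo-3,4,5-trimethoxyphenoxy)-3,7-dimethoxy-3,4-dihydro-2H-chromen-2-one | COc1cc2OC(=O)[C@H](OC)[C@H](Oc3cc(OC)c(OC)c(OC)c3Br)c2cc1OCc1ccccc1
A2 | alternative 1 | (2R,3R)-2-[5-(benzyloxy)-2-hydroxy-4-methoxyphenyl]-3,5,6,7-tetramethoxychroman-4-one | COc1cc(O)c([C@H]2Oc3cc(OC)c(OC)c(OC)c3C(=O)[C@@H]2OC)cc1OCc1ccccc1
A3 | alternative 2 | 3,4,5-trimethoxy-2-(trimethylsilyl)phenyl trifluoromethanesulfonate | COc1cc(OS(=O)(=O)C(F)(F)F)c([Si](C)(C)C)c(OC)c1OC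
A4 | alternative 2 | 3,4,5-trimethoxybenzyne | COC1=C(OC)C(OC)=CC#C1
A5 | alternative 2 | methyl (2R,3R)-3-[2,5-bis(benzyloxy)-4-methoxyphenyl]-3-hydroxy-2-methoxypropanoate | COc1cc(OCc2ccccc2)c([C@@H](O)[C@@H](OC)C(=O)OC)cc1OCc1ccccc1
A6 | alternative 2 | (2R,3R)-2-[2,5-bis(benzyloxy)-4-methoxyphenyl]-3,5,6,7-tetramethoxychroman-4-one | COc1cc(OCc2ccccc2)c([C@H]2Oc3cc(OC)c(OC)c(OC)c3C(=O)[C@@H]2OC)cc1OCc1ccccc1
A7 | alternative 3 | rac-2-[2,5-bis(benzyloxy)-4-methoxyphenyl]-2-(2-formyl-3,4,5-trimethoxyphenoxy)acetaldehyde | COc1cc(OCc2ccccc2)c(C(C=O)Oc2cc(OC)c(OC)c(OC)c2C=O)cc1OCc1ccccc1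
A8 | alternative 3 | (2R,3R)-2-[2,5-bis(benzyloxy)-4-methoxyphenyl]-3-hydroxy-5,6,7-trimethoxychroman-4-one | COc1cc(OCc2ccccc2)c([C@H]2Oc3cc(OC)c(OC)c(OC)c3C(=O)[C@@H]2O)cc1OCc1ccccc1
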